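**Plan**
- Target 13 is 2-(2-hydroxy-4,5-dimethoxyphenyl)-3,7,8-trimethoxy-4H-chromen-4-one, an achiral flavone. The retrosynthesis first removes a benzyl group from the 2'-oxygen, then cuts O1–C2 of ring C, then both carbon–carbon bonds to C2 (C1'–C2 and C2–C3).
- C2 lies at the carboxyl oxidation level between ring B carbon C1' and the methoxy-bearing C3. It is therefore supplied as carbon monoxide between a ring B aryl iodide and the enolate of the ring A methoxymethyl ketone.
- Forward: ring A ketone 5 comes from 1,2,3-trimethoxybenzene by acylation and ortho-demethylation. Ring B iodide 8 comes from 3,4-dimethoxyphenol by benzylation and iodination.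
- A three-component carbonylative aroylation joins the chain as open diketone 10. Acid then closes ring C and hydrogenolysis frees the 2'-phenol.
- Stereochemistry: the target has none. The single sp3 carbon created in 10 is racemic and is erased when ring C forms.

Key step: step 5

Remark: carbon monoxide is numbered as a starting material because it becomes C2. Diketone 10 is written in the diketo form although it should equilibrate with enol tautomers, which has no bearing on step 6.

Step 1
Reactants: 1 1,2,3-trimethoxybenzene; 2 methoxyacetyl chloride
Product: 3 2-methoxy-1-(2,3,4-trimethoxyphenyl)ethan-1-one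
Conditions: AlCl3 (1.3 equiv), CH2Cl2, −10 to 0 °C; ice/aq. HCl
Reagents that add atoms: none
Why: Friedel–Crafts acylation should occur at C4 of 1, the unhindered position para to one terminal methoxy group and ortho to the other, and the deactivated ketone product should not be acylated again, while the low temperature limits ether cleavage by the Lewis acid.

Step 2
Reactants: 3 2-methoxy-1-(2,3,4-trimethoxyphenyl)ethan-1-one
Product: 5 1-(2-hydroxy-3,4-dimethoxyphenyl)-2-methoxyethan-1-one, via dichloroboryl aryl ether 4 (not isolated)
Conditions: BCl3 (1.2 equiv, 1 M in CH2Cl2), CH2Cl2, −78 to 0 °C; then H2O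
Reagents that add atoms: none
Why: Chelation-directed Lewis-acid demethylation: BCl3 bridges the ketone oxygen and the ortho methoxy oxygen in a six-membered chelate, chloride removes only that methyl group to give 4, and water releases the hydrogen-bonded phenol, while the other aryl ethers and the slower-reacting aliphatic ether should survive at low temperature.

Step 3
Reactants: 6 3,4-dimethoxyphenol
Product: 7 4-(benzyloxy)-1,2-dimethoxybenzene
Conditions: BnBr (1.1 equiv), K2CO3, DMF, rt
Reagents that add atoms: benzyl bromide, BrCc1ccccc1
Why: Williamson ether synthesis of a phenoxide with a reactive benzylic halide is routine and has no competing site.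

Step 4
Reactants: 7 4-(benzyloxy)-1,2-dimethoxybenzene
Product: 8 1-(benzyloxy)-2-iodo-4,5-dimethoxybenzene
Conditions: NIS (1.05 equiv), CF3CO2H (10 mol %), MeCN, 0 °C to rt, dark
Reagents that add atoms: N-iodosuccinimide, O=C1CCC(=O)N1I
Why: Electrophilic aromatic iodination should go to the position ortho to the benzyloxy group and para to a methoxy group, the most activated open site, since the position between two oxygens is crowded and the benzyl ring is not activated.

Step 5
Reactants: 8 1-(benzyloxy)-2-iodo-4,5-dimethoxybenzene; 9 carbon monoxide; 5 1-(2-hydroxy-3,4-dimethoxyphenyl)-2-methoxyethan-1-one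
Product: 10 1-[2-(benzyloxy)-4,5-dimethoxyphenyl]-3-(2-hydroxy-3,4-dimethoxyphenyl)-2-methoxypropane-1,3-dione
Conditions: 5 (1.2 equiv), NaN(SiMe3)2 (3.5 equiv), THF, 0 °C; then 8, Pd(dba)2 (5 mol %), Xantphos (5 mol %), CO (1 atm), 70 °C; cold aq. NH4Cl
Reagents that add atoms: none
Why: Zerovalent palladium inserts into the C–I bond of 8, CO inserts to give a divalent aroylpalladium iodide (making C1'–C2), the enolate carbon of doubly deprotonated 5 displaces iodide, and reductive elimination makes C2–C3, the product resting as its stabilised enolate until the quench. The closest known reaction type is the palladium-catalysed carbonylative α-arylation of aryl ketones with aryl iodides to 1,3-diketones, together with the C-aroylation of dianions of 2-hydroxyaryl ketones used on the way to flavones. No ring closes, because dehydration of the enolate needs acid, which is supplied only in step 6. The one new sp3 carbon (the methoxy-bearing future C3) forms racemic and enolisable and is flattened when ring C is closed, so nothing has to control it. Carbonylation must outrun direct α-arylation, which would leave out C2, and the CO atmosphere, the iodide and the wide bite angle of Xantphos favour the acyl pathway. Capture must end at carbon, which the single α-methylene of 5 and the greater basicity of the enolate carbon secure, while any aryl ester formed at the phenoxide would be carried to carbon by the excess base (Baker–Venkataraman shift) and converge on 10.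

Step 6
Reactants: 10 1-[2-(benzyloxy)-4,5-dimethoxyphenyl]-3-(2-hydroxy-3,4-dimethoxyphenyl)-2-methoxypropane-1,3-dione
Product: 12 2-[2-(benzyloxy)-4,5-dimethoxyphenyl]-3,7,8-trimethoxy-4H-chromen-4-one, via 2-hydroxychromanone hemiketal 11 (not isolated)
Conditions: TsOH·H2O (20 mol %), toluene, 90 °C
Reagents that add atoms: none
Why: Acid-catalysed cyclodehydration (the closing stage of a Baker–Venkataraman flavone synthesis): only ring A carries a free phenol, which adds 6-exo-trig to the protonated ring B carbonyl to give hemiketal 11, and loss of water gives the conjugated pyranone, the benzyl ether keeping the ring B oxygen out of the closure.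

Step 7
Reactants: 12 2-[2-(benzyloxy)-4,5-dimethoxyphenyl]-3,7,8-trimethoxy-4H-chromen-4-one
Product: 13 2-(2-hydroxy-4,5-dimethoxyphenyl)-3,7,8-trimethoxy-4H-chromen-4-one
Conditions: H2 (1 atm), 10% Pd/C (palladium on carbon), EtOAc–MeOH, rt
Reagents that add atoms: none
Why: Catalytic hydrogenolysis cleaves the benzyl aryl ether, while the tetrasubstituted C2=C3 bond of the chromone (a vinylogous ester) and the methyl ethers should be inert at ambient pressure and temperature.

**Compound list**
1 | 1,2,3-trimethoxybenzene | COc1cccc(OC)c1OC | starting material
2 | methoxyacetyl chloride | COCC(=O)Cl | starting material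
3 | 2-methoxy-1-(2,3,4-trimethoxyphenyl)ethan-1-one | COCC(=O)c1ccc(OC)c(OC)c1OC | intermediate
4 | dichloro[2,3-dimethoxy-6-(methoxyacetyl)phenoxy]borane (dichloroboryl aryl ether) | COCC(=O)c1ccc(OC)c(OC)c1OB(Cl)Cl | intermediate (not isolated)
5 | 1-(2-hydroxy-3,4-dimethoxyphenyl)-2-methoxyethan-1-one | COCC(=O)c1ccc(OC)c(OC)c1O | intermediate
6 | 3,4-dimethoxyphenol | COc1ccc(O)cc1OC | starting material
7 | 4-(benzyloxy)-1,2-dimethoxybenzene | COc1ccc(OCc2ccccc2)cc1OC | intermediate
8 | 1-(benzyloxy)-2-iodo-4,5-dimethoxybenzene | COc1cc(I)c(OCc2ccccc2)cc1OC | intermediate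
9 | carbon monoxide | [C-]#[O+] | starting material
10 | 1-[2-(benzyloxy)-4,5-dimethoxyphenyl]-3-(2-hydroxy-3,4-dimethoxyphenyl)-2-methoxypropane-1,3-dione (racemic at the methoxy-bearing carbon) | COC(C(=O)c1ccc(OC)c(OC)c1O)C(=O)c1cc(OC)c(OC)cc1OCc1ccccc1 | intermediate
11 | 2-[2-(benzyloxy)-4,5-dimethoxyphenyl]-2-hydroxy-3,7,8-trimethoxy-2,3-dihydro-4H-chromen-4-one (mixture of stereoisomers) | COC1C(=O)c2ccc(OC)c(OC)c2OC1(O)c1cc(OC)c(OC)cc1OCc1ccccc1 | intermediate (not isolated)
12 | 2-[2-(benzyloxy)-4,5-dimethoxyphenyl]-3,7,8-trimethoxy-4H-chromen-4-one | COc1cc(OCc2ccccc2)c(-c2oc3c(OC)c(OC)ccc3c(=O)c2OC)cc1OC | intermediate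
13 | 2-(2-hydroxy-4,5-dimethoxyphenyl)-3,7,8-trimethoxy-4H-chromen-4-one | COc1cc(O)c(-c2oc3c(OC)c(OC)ccc3c(=O)c2OC)cc1OC | target

**Step count**
Total steps: 7. Longest linear sequence: 5 steps (steps 1, 2, 5, 6, 7 or steps 3, 4, 5, 6, 7).

**Steps most likely to fail**

Step 5. The aroylpalladium intermediate may be intercepted by silazide or phenoxide faster than by the hindered, doubly charged enolate carbon. The electron-rich, ortho-substituted iodide may also carbonylate slowly, so that hydrodehalogenation takes over. The fallback sets out from 8 and 5 and returns at 10 by the classical two-stage acyl transfer. Iodine–magnesium exchange on 8 (i-PrMgCl·LiCl, THF, 0 °C to rt) and a CO2 quench should give 2-(benzyloxy)-4,5-dimethoxybenzoic acid F1. Steglich esterification of F1 with phenol 5 (EDC·HCl, DMAP, CH2Cl2, rt) should give 2,3-dimethoxy-6-(methoxyacetyl)phenyl 2-(benzyloxy)-4,5-dimethoxybenzoate F2. A Baker–Venkataraman acyl shift (LiN(SiMe3)2, THF, −78 °C to rt) should then deliver diketone 10.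

Step 6. Hot acid may remove the benzyl group before the ring closes, which would let the ring B oxygen compete for closure onto the other carbonyl. It may also cause retro-Claisen cleavage of the 2-methoxy-1,3-diketone. The fallback sets out from 5 and 8 with 9 and returns at 12 without any acid step and without a new compound (F0). The carbonylative coupling is run with Pd(OAc)2, 1,4-bis(diphenylphosphino)butane and DBU in DMSO at 110–120 °C under CO. This is the known one-pot carbonylative flavone synthesis from 2-hydroxyaryl ketones and aryl halides, in which aroylation and base-induced ring closure through 10 and 11 follow one another in the same flask.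

Step 2. Boron trichloride may also cleave the aliphatic methoxy group through a five-membered chelate with the ketone, or go on to demethylate the neighbouring ring ether. The fallback sets out from 2 and returns at 5, bypassing steps 1 and 2 and every ether cleavage. Commercial 2,3-dimethoxyphenol F3 is acylated with 2 (Et3N, CH2Cl2, 0 °C) to give 2,3-dimethoxyphenyl methoxyacetate F4. A Fries rearrangement (BF3·OEt2, 90 °C) should then move the acyl group to the position ortho to the phenol oxygen and para to the 3-methoxy group, which is ketone 5.

**Further compounds**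
F1 | step 5 | 2-(benzyloxy)-4,5-dimethoxybenzoic acid | COc1cc(C(=O)O)c(OCc2ccccc2)cc1OC
F2 | step 5 | 2,3-dimethoxy-6-(methoxyacetyl)phenyl 2-(benzyloxy)-4,5-dimethoxybenzoate | COCC(=O)c1ccc(OC)c(OC)c1OC(=O)c1cc(OC)c(OC)cc1OCc1ccccc1
F0 | step 6 | none | none
F3 | step 2 | 2,3-dimethoxyphenol | COc1cccc(O)c1OC
F4 | step 2 | 2,3-dimethoxyphenyl methoxyacetate | COCC(=O)Oc1cccc(OC)c1OC
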